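The runs are simulated with constants of no real substance; the scatter is artificial.

The examiner opens with the readings; the candidate has to say what stands in Saturday's flask at the asked time.

| setting | Saturday's | Tuesday's | flask |
|---|---|---|---|
| L | 0.20 M | 0.40 M | 0.20 M |
| D | 15 mM (held) | 15 mM (held) | 15 mM (held) |
| remark | the very flask that is asked about, followed so far | run made earlier |  |
| time |  |  | 3.0 min |

| run | time / s | X / % | E / % |
|---|---|---|---|
| Saturday's | 10.0 | 15.6 | 5.8 |
| Saturday's | 12.0 | 18.2 | 8.0 |
| Saturday's | 20.0 | 29.1 | 21.0 |
| Tuesday's | 15.0 | 15.0 | 8.4 |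
| Tuesday's | 30.0 | 28.2 | 23.2 |
| Tuesday's | 40.0 | 38.4 | 33.7 |
| Tuesday's | 60.0 | 51.8 | 47.7 |
| Tuesday's | 80.0 | 64.8 | 61.7 |

(standard deviation of a reading: 1 percentage point)

- the X and E together standing at 3.0 min, as a percentage of the L charged
- concentration of G in solution at 3.0 min, in percent of saturation

- amounts and yields of X count E too
- given per volume of solution although it is solid: E
- at the start none of D is in solution
- G is what D becomes in solution

**What rate do the readings give?** Saturday's last reading has 29.1% of 0.20 M of L turned into X in 20.0 s, so on average 2.91 mM s⁻¹. Tuesday's last reading gives 3.24 mM s⁻¹.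

**And the order in L?** The logarithm of the rate ratio over that of the charge ratio reads 0.155. I therefore treat the making of X as roughly steady, with the scatter of the readings on that figure.

**Then what do you carry?** L is the limiting reagent, since D is held. Saturday's charge lasts 1.15 min at that rate, and this time, charge over rate, is the charge clock.

**Where does the asked time lie?** It lies 0.416 decades past the clock, and 0.954 decades past the last reading.

**The forecast says 98.5% for y and 98.7% of saturation, holding that “consumption is tiny”. Do you sign?** Not for y. I too expect [L] near nothing, but I give no figure. The asked time lies 1.85 min beyond the clock, and Saturday's readings end at 20.0 s, inside it, so they do not show whether X survives that stretch.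

The flask gives 25.8% for y and 76.0% of saturation.

    L + G → X (k = 4.50 M⁻¹ s⁻¹)
    G + X → Z (k = 5.80 M⁻¹ s⁻¹)
    E ⇌ X, rate k3*(cs3 - [X]) while solid is left; crystals form when [X] > cs3 (solubility = 16.0 mM, k = 1.10 s⁻¹)
    G → Q (k = 0.0320 s⁻¹)
    D ⇌ G, rate k5*(csat - [G]) (kL = 0.380 s⁻¹)

At 0.967 min, inside the clock of 1.15 min, Saturday's flask used G 2.1 times as fast in L + G as in G + X. At 3.0 min, 2.62 clocks in, with L at 0.069% of the charge, that ratio stood at 0.0071 and Z held 74.1%. The flask with 0.34 M of L has, at Saturday's rate, a clock of 1.95 min, so 3.0 min is 1.54 clocks for it, and there Z holds 37.2% while X and E together stand at 62.5%.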